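(The data are simulated with made-up constants, and the scatter is random.)

Read the autumn run first: it gives the clock for this bench.

| setting | autumn | dawn | eta | theta | epsilon | alpha |
|---|---|---|---|---|---|---|
| substrate | 0.041 M | 0.15 M | 0.030 M | 0.040 M | 0.060 M | 0.10 M |
| enzyme | 0.01 mol% | 0.01 mol% | 0.01 mol% | 0.01 mol% | 0.01 mol% | 0.01 mol% |
| remark | run made earlier | run made earlier |  |  |  |  |
| time |  |  | 40 h | 40 h | 40 h | 40 h |

| run | time / h | product / % |
|---|---|---|
| autumn | 6.00 | 73.9 |
| autumn | 12.0 | 93.2 |
| autumn | 15.0 | 96.0 |
| autumn | 25.0 | 100.1 |
| autumn | 30.0 | 98.9 |
| dawn | 6.00 | 95.9 |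
| dawn | 12.0 | 100.5 |
| dawn | 15.0 | 99.3 |
| dawn | 25.0 | 99.5 |
| dawn | 30.0 | 99.7 |

(standard deviation of a reading: 0.5 percentage points)

- a reading or a percentage of product counts all its forms, free or not
- the concentration of product that is asked is that of its free form alone
- "hardly changes" means that all values lie within two and a half points (for a concentration: within two and a half percent of the largest)

1. [product] (only what is free in solution) at the end for eta, theta, epsilon, alpha, in this order
2. how the row runs (falls all the way / falls, then rises / rises, then falls / rises all the way / hardly changes)

1. In the autumn run, 73.9% product after 6.00 h gives a pseudo-first-order constant k, the negative logarithm of the fraction of substrate remaining divided by time, of 0.224 h⁻¹. The substrate half-life τ, the time in which the remaining substrate halves, is then 3.10 h.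

2. The enzyme loading is fixed in mol%, so enzyme concentration follows the charge. If the rate is first order in enzyme, τ varies inversely with the charge, which gives 4.23 h for eta.

3. The dawn run reads τ = 1.30 h, longer than the scaled 0.846 h, so the scaling does not carry to the dawn charge. By my reckoning, τ for alpha lies between 1.30 h and 3.10 h.

4. Eta has the lowest charge, and 40 h spans 9.46 of its half-lives. The reckoned substrate left on arrival is 0.142% of the charge.

5. Leave the flasks closed and stirred. A reading counts product in all its forms, so a value near 100% does not show what is dissolved. My row is the charge of each flask, held as an upper bound.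

The forecast gives 0.03 M, 0.04 M, 0.06 M and 0.1 M, a row that rises all the way: “Free product is therefore about equal to the substrate charged”.

The flask gives 0.0299 M, 0.0399 M, 0.0599 M and 0.0640 M, a row that rises all the way.

    crystals ⇌ product, rate k1*(cs1 - [product]) while solid is left; crystals form when [product] > cs1 (solubility = 0.0640 M, k = 0.840 h⁻¹)
    substrate + enzyme → product + enzyme, rate k2*[substrate]*[enzyme]/(1 + ([substrate]/Km2)) (0.0530 M, k = 80000 L mol⁻¹ h⁻¹)
    enzyme + product → spent catalyst (k = 1.10 L mol⁻¹ h⁻¹)

In eta, half of the turnover of substrate into product up to the asked time is done by 4.10 h, close to the reckoned 4.23 h and shorter than the 40 h run, while the half-life of dissolved product against conversion with enzyme into spent catalyst, 9100 d at 4.10 h, is longer than the run. For theta, τ scales to 3.17 h, which reckons 1.26% of the substrate left at 20.0 h where theta holds 1.50%; alpha, charged at 0.10 M, above the 0.064 M at which crystals form, holds 36.0% of its charge as crystals at 40.0 h, with free product at 0.0640 M.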